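In a one-step world each reagent makes one target, so 0.700 equiv of reagent would end at 70.0% target, with the remaining substrate beside it.

all flasks: substrate 0.20 M; free catalyst 2.6 mol%

| flask | reagent | remark | time |
|---|---|---|---|
| alpha | 0.70 equiv | the very flask that is asked about, followed so far |  |
| epsilon | 1 equiv | run made earlier |  |
| flask | 0.700 equiv |  | 12 h |

| run | time / min | target / % | substrate / % |
|---|---|---|---|
| alpha | 50.0 | 36.6 | 59.3 |
| alpha | 150 | 50.8 | 34.1 |
| alpha | 240 | 50.2 | 31.1 |
| alpha | 360 | 48.5 | 30.5 |
| alpha | 600 | 46.6 | 29.4 |
| alpha | 720 | 48.4 | 31.0 |
| epsilon | 3.00 | 4.1 | 95.3 |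
| epsilon | 5.00 | 6.8 | 92.9 |
| epsilon | 8.00 | 10.5 | 87.8 |
| epsilon | 15.0 | 19.5 | 79.6 |
| epsilon | 25.0 | 31.6 | 68.6 |
| epsilon | 40.0 | 44.3 | 52.3 |

(readings scatter by 0.5 percentage points)

- Thursday's: at 12 h add free catalyst, 100% of the amount charged, then wait 12 h
- Friday's: change nothing and wait 12 h more
- Tuesday's: at 12 h add reagent, 50.0% of the amount charged, then wait 12 h
- Sunday's: at 12 h take out 90% of the target then present, then wait 12 h

- target taken out counts as made
- additions bring no volume worth counting

- target, in percent of the substrate first charged, at 12 h
- which option adds most target ("none" when 2 percentage points or less is all one gets) (Thursday's / Friday's / Tuesday's / Sunday's / none)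
- target present, with what was taken out counted in, in percent of the substrate first charged, after Thursday's
- target present, with what was taken out counted in, in percent of the substrate first charged, after Sunday's

The alpha run is this flask followed so far. From 240 min on its substrate reads about 30.5%, so 69.5% was consumed, close to what the reagent charge allows: reagent is the limiting reagent. But target reads about 48.4%. So we fold the readings into one dimensionless number, the kept share, 0.697: target standing per substrate consumed, once the readings have gone flat. Multiplied by the consumable share, it gives 48.8% for the flask at 12 h.

Is one number enough? Not early: the same ratio reads 0.899 at 50.0 min and 0.771 at 150 min, higher than the kept share. So in the alpha run the ratio falls with time, and the kept share is read from its flat stretch.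

Thursday's and Friday's bring no reagent, and the alpha readings show about as much substrate consumed as the reagent charge allows, so we expect no gain. Tuesday's lifts the total reagent to 105% of the substrate charged, more than that charge, so the kept share puts target at 69.7%. By this reckoning Sunday's takes out 43.9%; if the rest splits anew, our total is 62.1%, less than our figure for Tuesday's.

The forecast gave 48% (46.8% to 49.3%) at 12 h, Tuesday's as the best option, 48% after Thursday's and 61.5% after Sunday's, the first and last lower than our figures , and it called the deficit “a reversible sink”.

The flask gives 47.6%, Tuesday's adding 20 percentage points, then 47.6% after Thursday's and 61.3% after Sunday's. The missing part stands as isomer of the product, 22.4% at 720 min. Started from the computed target, the kept share puts Sunday's at 61.8%.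

    reagent + free catalyst ⇌ catalyst intermediate A (K = 15.0 M⁻¹, k = 4.08 M⁻¹ min⁻¹)
    substrate + catalyst intermediate A → catalyst intermediate B (k = 90.0 M⁻¹ min⁻¹)
    catalyst intermediate B → free catalyst + target (k = 2.37 min⁻¹)
    catalyst intermediate B → spent catalyst (k = 0.00135 min⁻¹)
    target + free catalyst ⇌ isomer of the product + free catalyst, rate k5*[free catalyst]*[target] forward; the back reaction follows from the equilibrium constant (K = 0.470, k = 0.815 M⁻¹ min⁻¹)

In the neighbour flask with 0.170 equiv of reagent, the kept share gives 11.8%. That flask computes to 11.6%, with 83.0% substrate remaining.

(The runs were generated by integration with made-up constants; the scatter is artificial.)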